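All runs are simulated on assumed constants; the scatter is artificial.

Substrate in amber, the flask asked about, falls far faster than its product rises: at 0.417 h substrate reads 50.5 % and product 0 %.

common to all: free catalyst 7.9 mM
- amber: substrate 0.10 M; reagent 0.10 M; the very flask that is asked about, followed so far
- green: substrate 0.15 M; reagent 0.10 M; run made earlier
- flask: substrate 0.10 M; reagent 0.100 M

| run | time / h | product / % | substrate / % |
|---|---|---|---|
| amber | 0.417 | 0 | 50.5 |
| amber | 1.00 | 0.1 | 28.7 |
| amber | 2.00 | 0.3 | 22.3 |
| amber | 3.00 | 1.3 | 20.9 |
| green | 1.33 | 0 | 25.4 |
| green | 4.00 | 2.7 | 20.4 |
| green | 6.00 | 1.6 | 21.5 |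
| green | 10.0 | 4.3 | 20.7 |

(readings scatter by 0.5 percentage points)

- apparent order in reagent when 20 % of the substrate are converted (percent change of the rate of making product for one percent more reagent charged)
- apparent order in free catalyst when 20 % of the substrate are converted (percent change of the rate of making product for one percent more free catalyst charged)
- factor on the rate of making product when 20 % of the substrate are converted if reagent is charged twice over

We bracket the answer by two times. Amber's substrate relaxes towards 20.9 % with a rate constant of about 2.36 h⁻¹, so 20 % conversion comes at about 0.124 h. Green's last reading gives product a steady gain of 0.430 % of the charge per hour. Amber's 0.3 % at 2.00 h then puts the start of that stream near 1.30 h. This is the filling time, the delay before the steady product stream starts, or induction period. It is rough, since that reading carries a scatter of 0.5 percentage points.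

From above: if reagent enters once on the way to product, its order is at most one and doubling gives at most two. From below: we assume reagent's step takes about one filling time. Then by 0.124 h that step has drained a fraction of about 0.0950 of what it feeds, so the order is at least 0.905. With reagent charged twice over, the same step drains a fraction of about 0.190 instead, so the doubling factor is at least about 1.82. No run varies reagent, so this floor rests on that assumption. For free catalyst we claim only the ceiling of one.

The forecast gives 0.9, 0.8 and 1.85, reasoning that “the rate likely goes as reagent to the first power, and probably as catalyst too”. Its reagent order stands at our floor.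

The flask gives 0.95, 0.80 and 1.90.

    reagent + catalyst intermediate B → catalyst intermediate C (k = 17.0 M⁻¹ h⁻¹)
    catalyst intermediate C → free catalyst + product (k = 2.40 h⁻¹)
    substrate ⇌ dormant form (K = 3.60, k = 1.80 h⁻¹)
    catalyst intermediate A → catalyst intermediate B (k = 0.350 h⁻¹)
    substrate + free catalyst ⇌ catalyst intermediate A (K = 15.0 M⁻¹, k = 20.0 M⁻¹ h⁻¹)

The rate of making product at 0.119 h was 4.78 × 10⁻⁶ M h⁻¹, and at 0.923 h it stood 85 times higher. With that time, the filling time gives a floor of 0.909, and the order lies above it. In green, the first reading came at about one filling time, at 1.33 h, and its product read 0 %.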